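**Assumptions (one line):** 2,6-dimethoxytoluene, 3-(trimethylsilyl)propynal, tert-butyl (triphenylphosphoranylidene)acetate and methyl orsellinate are commercial. The target C7 is (R) by CIP from the given SMILES, and the enantiomer of chiral iodoarene 15 that gives 7R is chosen by screening.

## Retrosynthetic overview
1. Mitorubrinic acid comes from global acid deprotection (two aryl MOM ethers and the tBu ester) of the 7-aroyloxy azaphilone 16.
2. The key step is a direct enantioselective dearomative acyloxylation at C7 of the achiral isochromenone enol 11. A chiral λ3-iodane carrying the orsellinate ligand sets the quaternary C–O stereocentre and installs the hindered ester in one operation. This avoids a 7-hydroxy intermediate and the acylation of a hindered tertiary alcohol.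
3. The pyran ring comes from Ag(I) 6-endo cycloisomerization of an o-alkynylbenzaldehyde, which comes from Sonogashira coupling of a tBu enynoate with an aryl bromide.
4. The aryl bromide comes from sterically controlled Ir C–H borylation of 2,6-dimethoxytoluene at the position meta to both OMe groups, then bromination, formylation and demethylation.
5. Ring order: commercial benzene ring, then pyran (cycloisomerization), then cyclohexadienedione with the C7 stereocentre (dearomatization).

## Route

**Step 1**
Reactants: 1 (3-(trimethylsilyl)propynal); 2 (tert-butyl (triphenylphosphoranylidene)acetate)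
Product: 3 (tert-butyl (E)-5-(trimethylsilyl)pent-2-en-4-ynoate)
Conditions: CH2Cl2, 25 °C, 12 h; chromatography to remove the minor Z isomer
Reagents that add atoms: none (Ph3P=O is lost)
Why: Wittig olefination with a stabilized ylide is E-selective, and no stereocentre is formed.

**Step 2**
Reactants: 3
Product: 4 (tert-butyl (E)-pent-2-en-4-ynoate)
Conditions: TBAF, AcOH, THF, 0 °C, 15 min; kept as a solution because it is volatile
Reagents that add atoms: none
Why: Fluoride C–Si cleavage buffered with AcOH avoids base-mediated conjugate addition to the enyne and leaves the tBu ester intact.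

**Step 3**
Reactants: 5 (2,6-dimethoxytoluene)
Product: 6 (2-(3,5-dimethoxy-4-methylphenyl)-4,4,5,5-tetramethyl-1,3,2-dioxaborolane)
Conditions: [Ir(cod)OMe]2 (1.5 mol %), dtbpy (3 mol %), B2pin2, THF, 80 °C
Reagents that add atoms: B2pin2, CC1(C)OB(OC1(C)C)B1OC(C)(C)C(C)(C)O1
Why: Ir-catalysed C–H borylation is governed by sterics, so only C4 (no ortho substituents, meta to both OMe groups) reacts, which is the carbon that becomes C4a.

**Step 4**
Reactants: 6
Product: 7 (5-bromo-1,3-dimethoxy-2-methylbenzene)
Conditions: CuBr2 (3 equiv), MeOH/H2O 1:1, 90 °C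
Reagents that add atoms: CuBr2, Br[Cu]Br
Why: Cu(II)-mediated ipso-bromodeboronation of the arylboronate retains the meta regiochemistry set in Step 3.

**Step 5**
Reactants: 7
Product: 8 (2-bromo-4,6-dimethoxy-5-methylbenzaldehyde)
Conditions: Cl2CHOMe, TiCl4, CH2Cl2, 0 °C → 25 °C
Reagents that add atoms: dichloromethyl methyl ether, COC(Cl)Cl
Why: Rieche formylation occurs ortho to OMe and para to the other OMe. The two positions are equivalent, so there is one regioisomer, and this puts the CHO next to the C–Br carbon.

**Step 6**
Reactants: 8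
Product: 9 (2-bromo-4,6-dihydroxy-5-methylbenzaldehyde)
Conditions: BBr3 (4 equiv), CH2Cl2, −78 → 25 °C
Reagents that add atoms: none
Why: BBr3 cleaves both aryl methyl ethers, and the ortho-OH is stabilized by an H-bond to the CHO. The free phenols are needed for the later dearomatization.

**Step 7**
Reactants: 9; 4
Product: 10 (tert-butyl (E)-5-(2-formyl-3,5-dihydroxy-4-methylphenyl)pent-2-en-4-ynoate)
Conditions: PdCl2(PPh3)2 (5 mol %), CuI (10 mol %), Et3N (5 equiv), DMF, 50 °C
Reagents that add atoms: none
Why: Sonogashira coupling of the aldehyde-activated aryl bromide with a terminal alkyne; the phenols are tolerated with excess base, and the E-olefin is retained.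

**Step 8**
Reactants: 10
Product: 11 (tert-butyl (E)-3-(6-hydroxy-7-methyl-8-oxo-8H-isochromen-3-yl)acrylate)
Conditions: AgOTf (10 mol %), 2,6-di-tert-butyl-4-methylpyridine (20 mol %), CH2Cl2, 25 °C
Reagents that add atoms: none (an isomerization)
Why: Ag(I) π-activation of the alkyne, 6-endo-dig attack by the aldehyde oxygen to give a 2-benzopyrylium, then peri-phenol deprotonation and protodemetalation give the neutral isochromenone. It is achiral, and its C6-OH/C8=O enol is the 7-methyl azaphilone enol.

**Step 9**
Reactants: 12 (methyl orsellinate)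
Product: 13 (methyl 2,4-bis(methoxymethoxy)-6-methylbenzoate)
Conditions: NaH (2.5 equiv), MOMCl (2.5 equiv), DMF, 0 °C → 25 °C
Reagents that add atoms: MOMCl, ClCOC
Why: Williamson-type O-alkylation of both phenoxides gives acid-labile, I(III)-inert protection of the orsellinate.

**Step 10**
Reactants: 13
Product: 14 (2,4-bis(methoxymethoxy)-6-methylbenzoic acid)
Conditions: KOH, EtOH/H2O 4:1, 85 °C, 24 h; then citric acid to pH 4
Reagents that add atoms: water, O (hydroxide oxygen ends up in the acid OH)
Why: Forced saponification of the 2,6-disubstituted methyl ester; the MOM ethers are base-stable and the mild acidic work-up avoids cleaving them.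

**Step 11**
Reactants: 11; 14; 15 (chiral iodoarene)
Product: 16 (tert-butyl (E)-3-[(7R)-7-{[2,4-bis(methoxymethoxy)-6-methylbenzoyl]oxy}-7-methyl-6,8-dioxo-7,8-dihydro-6H-isochromen-3-yl]acrylate)
Conditions: 15 (1.3 equiv) + AcOOH (1.4 equiv), CH2Cl2, 0 °C; concentrate; 14 (3 equiv), CH2Cl2, concentrate ×2 (forms Ar*I(O2CAr')2); then 11, CH2Cl2, −40 °C, 24 h
Reagents that add atoms: none (AcOOH only oxidizes the iodine, and 15 is recovered)
Why: Proposed new method: enantioselective hydroxy-free dearomative α-acyloxylation. The electron-rich C7 enol exchanges onto the chiral bis(aroyloxy)-λ3-iodane at oxygen. A six-membered [3,3]-type transfer of the iodane-bound carboxylate oxygen to C7 (the Koser-type α-oxyfunctionalization pattern) then expels Ar*I and creates the quaternary C–O stereocentre intramolecularly. One enol face is selected by the C2-symmetric lactamide arms. The closest known chemistry is chiral-iodoarene oxidative dearomatization of phenols, and Pb(OAc)4 or PIFA acyloxylation of azaphilone enols, which is racemic.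

**Step 12**
Reactants: 16
Product: 17 (mitorubrinic acid)
Conditions: TFA/CH2Cl2 1:4, 1,3,5-trimethoxybenzene (5 equiv, cation scavenger), 0 → 25 °C, 2 h; C18 HPLC
Reagents that add atoms: none
Why: Acidolysis removes the tBu ester and both aryl MOM ethers together. The fully substituted C7 has no α-H and cannot epimerize, and the azaphilone core tolerates TFA.

## Compound list
1 | 3-(trimethylsilyl)propynal | C[Si](C)(C)C#CC=O | starting material
2 | tert-butyl (triphenylphosphoranylidene)acetate | CC(C)(C)OC(=O)C=P(c1ccccc1)(c1ccccc1)c1ccccc1 | starting material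
3 | tert-butyl (E)-5-(trimethylsilyl)pent-2-en-4-ynoate | C[Si](C)(C)C#C/C=C/C(=O)OC(C)(C)C | intermediate
4 | tert-butyl (E)-pent-2-en-4-ynoate | C#C/C=C/C(=O)OC(C)(C)C | intermediate
5 | 2,6-dimethoxytoluene | COc1cccc(OC)c1C | starting material
6 | 3,5-dimethoxy-4-methylphenyl-Bpin | COc1cc(B2OC(C)(C)C(C)(C)O2)cc(OC)c1C | intermediate
7 | 5-bromo-1,3-dimethoxy-2-methylbenzene | COc1cc(Br)cc(OC)c1C | intermediate
8 | 2-bromo-4,6-dimethoxy-5-methylbenzaldehyde | COc1cc(Br)c(C=O)c(OC)c1C | intermediate
9 | 2-bromo-4,6-dihydroxy-5-methylbenzaldehyde | O=Cc1c(Br)cc(O)c(C)c1O | intermediate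
10 | tert-butyl (E)-5-(2-formyl-3,5-dihydroxy-4-methylphenyl)pent-2-en-4-ynoate | O=Cc1c(C#C/C=C/C(=O)OC(C)(C)C)cc(O)c(C)c1O | intermediate
11 | tert-butyl (E)-3-(6-hydroxy-7-methyl-8-oxo-8H-isochromen-3-yl)acrylate | O=C1C(C)=C(O)C=C2C=C(/C=C/C(=O)OC(C)(C)C)OC=C12 | intermediate
12 | methyl orsellinate | COC(=O)c1c(C)cc(O)cc1O | starting material
13 | methyl 2,4-bis(methoxymethoxy)-6-methylbenzoate | COC(=O)c1c(C)cc(OCOC)cc1OCOC | intermediate
14 | 2,4-bis(methoxymethoxy)-6-methylbenzoic acid | Cc1cc(OCOC)cc(OCOC)c1C(=O)O | intermediate
15 | 1,3-bis{[1-(mesitylamino)-1-oxopropan-2-yl]oxy}-2-iodobenzene (chiral iodoarene, recovered; one enantiomer, whose hand the structure does not show) | Cc1cc(C)c(NC(=O)C(C)Oc2cccc(OC(C)C(=O)Nc3c(C)cc(C)cc3C)c2I)c(C)c1 | reagent (catalyst-type auxiliary)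
16 | MOM/tBu-protected 7-aroyloxy azaphilone | Cc1cc(OCOC)cc(OCOC)c1C(=O)O[C@]1(C)C(=O)C=C2C=C(/C=C/C(=O)OC(C)(C)C)OC=C2C1=O | intermediate
17 | mitorubrinic acid | Cc1cc(O)cc(O)c1C(=O)O[C@]1(C)C(=O)C=C2C=C(/C=C/C(=O)O)OC=C2C1=O | target

## Totals
Total steps: 12. Longest linear sequence: 8 (Steps 3, 4, 5, 6, 7, 8, 11, 12).

## Three steps most likely to fail
1. **Step 11 (asymmetric acyloxylation).** The enantioselectivity and yield with a hindered aroyl carboxylate at a tertiary carbon are unproven.
   Fallback: do the enantioselective hydroxylative dearomatization of 11 with a Cu(II)/(−)-sparteine/O2 system to give the 7-hydroxy azaphilone, then acylate with the acid chloride of 14 using DMAP.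
2. **Step 8 (cycloisomerization regiochemistry).** The electron-poor enynoate may favour 5-exo over 6-endo closure.
   Fallback: couple an alkynyl acetal (propargyl aldehyde diethyl acetal) in Step 7 instead, cyclize it 6-endo, hydrolyse to the 3-formyl isochromenone, and install the acrylate by Wittig olefination with 2 before the dearomatization.
3. **Step 12 (global deprotection).** The azaphilone may degrade in TFA, or liberated MOM cations may re-alkylate the phenols.
   Fallback: use 2,4-bis(allyloxy)-6-methylbenzoic acid and allyl (E)-pent-2-en-4-ynoate earlier in the route, then remove all allyl groups in one neutral Pd(PPh3)4/PhSiH3 step.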